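**Retrosynthetic overview**
1. Target ⇐ methylenation of a spiro[5.5] ketone (C1=O) that already carries both C–Br centres, the tertiary alcohol and the spiro centre.
2. Spiro ketone ⇐ key 5→6 ring expansion. The CMe2 carbon (C5) shifts 1,2 from carbinol C1 to a cation at C6 of a 1-(cyclohexenyl)cyclopentanol, which makes ring A and sets C6.
3. Ring B trans-bromohydrin ⇐ bromide opening of a catalyst-controlled epoxide of a 1,4-diene. Ring B ⇐ cobalt-catalysed formal [4+2] of isoprene with an ethynyl carbinol.
4. Ethynyl carbinol ⇐ ethynyl Grignard + (S)-3-bromo-2,2-dimethylcyclopentanone ⇐ bromonium-triggered 1,2-methyl shift of (R)-1,2-dimethylcyclopent-2-enol ⇐ 2-methylcyclopent-2-enone + Me2Zn (asymmetric).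
5. Ring order: cyclopentane (bought in) → ring B → ring A (by enlarging the cyclopentane).

Assumption: atom labels follow the target SMILES (C1 = C(=CH2), C2, C3, C4 = CHBr, C5 = CMe2, C6 = spiro, C7, C8, C9 = C(CH3)OH, C10 = CHBr, C11). The enantiomer of each chiral catalyst is chosen from its usual induction model.

Step 1
Reactants: 1 2-methylcyclopent-2-en-1-one
Product: 2 (R)-1,2-dimethylcyclopent-2-en-1-ol
Conditions: Me2Zn (2 equiv), Ti(OiPr)4 (1.2 equiv), trans-cyclohexane-1,2-diamine bis(2-hydroxycamphor-10-sulfonamide) ligand (10 mol %), toluene–hexane, 25 °C; then H2O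
Reagents that add atoms: dimethylzinc, C[Zn]C
Why: Titanium-mediated catalytic asymmetric 1,2-addition of a dialkylzinc to an α-substituted cyclic enone, in which the chiral bis(sulfonamide)diol–titanium complex shields one carbonyl face, the α-methyl group suppresses 1,4-addition, and the ligand enantiomer is picked to give the R carbinol.

Step 2
Reactants: 2 (R)-1,2-dimethylcyclopent-2-en-1-ol
Product: 3 (S)-3-bromo-2,2-dimethylcyclopentan-1-one
Conditions: NBS (1.05 equiv), CH2Cl2, −40 → 0 °C, dark
Reagents that add atoms: N-bromosuccinimide, O=C1CCC(=O)N1Br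
Why: Halogenative semipinacol rearrangement (1,2-methyl shift), in which Br+ adds to the CH= carbon on the face syn to the small, hydrogen-bonding OH and the antiperiplanar carbinol methyl migrates to the tertiary cationic carbon as C=O forms, so the R carbinol centre is traded stereospecifically for the S C–Br centre (C4) and the CMe2 carbon (C5) is created.

Step 3
Reactants: 3 (S)-3-bromo-2,2-dimethylcyclopentan-1-one; 4 ethynylmagnesium bromide
Product: 5 (1S,3S)-3-bromo-1-ethynyl-2,2-dimethylcyclopentan-1-ol (OH cis to Br)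
Conditions: THF, −78 → 0 °C; then H2O
Reagents that add atoms: none
Why: Grignard 1,2-addition of a small, weakly basic acetylide that occurs mainly anti to the bromine and is kept cold so the magnesium alkoxide does not undergo Grob fragmentation, and whose new carbinol centre is erased in step 7 so its ratio does not matter.

Step 4
Reactants: 5 (1S,3S)-3-bromo-1-ethynyl-2,2-dimethylcyclopentan-1-ol; 6 isoprene (2-methylbuta-1,3-diene)
Product: 7 (1S,3S)-3-bromo-2,2-dimethyl-1-(4-methylcyclohexa-1,4-dien-1-yl)cyclopentan-1-ol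
Conditions: CoBr2(dppe) (10 mol %), Zn (20 mol %), ZnI2 (20 mol %), CH2Cl2, 25 °C
Reagents that add atoms: none
Why: Cobalt-catalysed formal [4+2] cycloaddition of a 1,3-diene with an unactivated terminal alkyne through a cobaltacycle of monovalent cobalt, in which the dppe ligand gives the 1,4 ("para") regioisomer, no stereocentre is formed, and the neopentyl secondary bromide is too hindered to react with the catalyst.

Step 5
Reactants: 7 (1S,3S)-3-bromo-2,2-dimethyl-1-(4-methylcyclohexa-1,4-dien-1-yl)cyclopentan-1-ol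
Product: 8 (1S,3S)-3-bromo-2,2-dimethyl-1-[(1S,6R)-6-methyl-7-oxabicyclo[4.1.0]hept-3-en-3-yl]cyclopentan-1-ol
Conditions: ent-Shi ketone (L-sorbose-derived 1,2:4,5-di-O-isopropylidene-L-erythro-2,3-hexodiulo-2,6-pyranose, 30 mol %), Oxone, K2CO3, Bu4NHSO4 (cat.), MeCN–CH2(OMe)2 / aq. Na2B4O7–Na2EDTA, 0 °C
Reagents that add atoms: potassium peroxymonosulfate (KHSO5 of Oxone), [K+].[O-]S(=O)(=O)OO
Why: Shi asymmetric epoxidation, in which the chiral dioxirane attacks only the unhindered, electron-richer methyl-bearing alkene (the other is shielded by the quaternary carbinol and deactivated by its oxygen) and, because the flat diene ring has no facial bias, the catalyst's spiro transition state fixes C9 and C10, the minor isomer being a separable diastereomer.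

Step 6
Reactants: 8 (1S,3S)-3-bromo-2,2-dimethyl-1-[(1S,6R)-6-methyl-7-oxabicyclo[4.1.0]hept-3-en-3-yl]cyclopentan-1-ol
Product: 9 (1S,3S)-3-bromo-1-[(4R,5R)-5-bromo-4-hydroxy-4-methylcyclohex-1-en-1-yl]-2,2-dimethylcyclopentan-1-ol
Conditions: Li2NiBr4 (1.5 equiv), THF, 0 → 25 °C; then H2O
Reagents that add atoms: dilithium tetrabromonickelate Li2NiBr4, [Li+].[Li+].[Ni+2].[Br-].[Br-].[Br-].[Br-]
Why: SN2 epoxide opening by soft bromide at the less substituted carbon C10 with inversion, which leaves the tertiary C9–O bond untouched and gives the trans-bromohydrin with C9 (R) and C10 (R) as in the target.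

Step 7
Reactants: 9 (1S,3S)-3-bromo-1-[(4R,5R)-5-bromo-4-hydroxy-4-methylcyclohex-1-en-1-yl]-2,2-dimethylcyclopentan-1-ol
Product: 11 (4S,6S,8R,9R)-4,8-dibromo-9-hydroxy-5,5,9-trimethylspiro[5.5]undecan-1-one, via C6 tertiary cation 10 (not isolated)
Conditions: (R,R)-Co(salen) complex C36H52CoN2O2 (divalent cobalt, 5 mol %), 1-fluoro-2,4,6-trimethylpyridinium triflate (1.5 equiv), (HMe2Si)2O (1.5 equiv), acetone, 0 → 25 °C
Reagents that add atoms: none
Why: Proposed new method: a cobalt hydride made from the salen complex, the N-fluoropyridinium oxidant and the silane transfers a hydrogen atom to the less substituted alkene carbon C7; the tertiary C6 radical is oxidised (through an alkyl complex of tetravalent cobalt or by electron transfer) to cation 10; the more substituted C1–C5 bond then shifts to C6 while C1–OH becomes C=O (semipinacol 5→6 ring expansion), with C5 entering equatorially on the ring B chair that keeps C10–Br and C9–OH equatorial, because the other chair would force C1 into a 1,3-diaxial clash with Br, so C5 ends cis to C10–Br as the target requires; the closest known reaction type is the cobalt-salen hydrogen-atom-transfer/radical–polar-crossover semipinacol rearrangement of tertiary allylic alcohols bearing 1,1-disubstituted alkenes, which has not been shown for an endocyclic trisubstituted alkene, for a spiro centre next to a quaternary carbon, or with remote 1,3-stereocontrol.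

Step 8
Reactants: 11 (4S,6S,8R,9R)-4,8-dibromo-9-hydroxy-5,5,9-trimethylspiro[5.5]undecan-1-one
Product: 12 (2R,3R,6R,8S)-2,8-dibromo-3,7,7-trimethyl-11-methylidenespiro[5.5]undecan-3-ol (target)
Conditions: Cp2Ti(μ-Cl)(μ-CH2)AlMe2 (3 equiv), pyridine, THF–toluene, −40 → 25 °C; then aq. NaHCO3
Reagents that add atoms: Tebbe reagent Cp2Ti(μ-Cl)(μ-CH2)AlMe2 (Cp drawn σ-bonded), C[Al-]1(C)C[Ti](C2C=CC=C2)(C2C=CC=C2)[Cl+]1
Why: Tebbe methylenation, in which the non-basic titanium methylidene adds to the hindered carbonyl by [2+2] and cycloreverts to the alkene, the first equivalent only metalates the tertiary OH, the conformationally locked trans-diequatorial bromohydrin cannot close to an epoxide, and no stereocentre is touched.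

**Compound list**
1 | 2-methylcyclopent-2-en-1-one | CC1=CCCC1=O | starting material
2 | (R)-1,2-dimethylcyclopent-2-en-1-ol | O[C@]1(C)CCC=C1C | intermediate
3 | (S)-3-bromo-2,2-dimethylcyclopentan-1-one | O=C1CC[C@H](Br)C1(C)C | intermediate
4 | ethynylmagnesium bromide | C#C[Mg]Br | starting material
5 | (1S,3S)-3-bromo-1-ethynyl-2,2-dimethylcyclopentan-1-ol | C#C[C@@]1(O)CC[C@H](Br)C1(C)C | intermediate
6 | isoprene | C=CC(C)=C | starting material
7 | (1S,3S)-3-bromo-2,2-dimethyl-1-(4-methylcyclohexa-1,4-dien-1-yl)cyclopentan-1-ol | CC1=CCC(=CC1)[C@@]2(O)CC[C@H](Br)C2(C)C | intermediate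
8 | (1S,3S)-3-bromo-2,2-dimethyl-1-[(1S,6R)-6-methyl-7-oxabicyclo[4.1.0]hept-3-en-3-yl]cyclopentan-1-ol | C[C@@]12CC=C(C[C@@H]1O2)[C@@]3(O)CC[C@H](Br)C3(C)C | intermediate
9 | (1S,3S)-3-bromo-1-[(4R,5R)-5-bromo-4-hydroxy-4-methylcyclohex-1-en-1-yl]-2,2-dimethylcyclopentan-1-ol | C[C@@]1(O)CC=C(C[C@H]1Br)[C@@]2(O)CC[C@H](Br)C2(C)C | intermediate
10 | tertiary cyclohexyl cation at C6 (from H addition to C7 of 9), not isolated | C[C@@]1(O)CC[C+](C[C@H]1Br)[C@@]2(O)CC[C@H](Br)C2(C)C | intermediate
11 | (4S,6S,8R,9R)-4,8-dibromo-9-hydroxy-5,5,9-trimethylspiro[5.5]undecan-1-one | O=C1CC[C@H](Br)C(C)(C)[C@@]12CC[C@@](C)(O)[C@H](Br)C2 | intermediate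
12 | (2R,3R,6R,8S)-2,8-dibromo-3,7,7-trimethyl-11-methylidenespiro[5.5]undecan-3-ol | C=C1CC[C@H](Br)C(C)(C)[C@@]12CC[C@@](C)(O)[C@H](Br)C2 | target

Total step count: 8. Longest linear sequence: 8.

**Three steps most likely to fail**

(a) Ring expansion 9 → 11 (step 7, the new reaction).
- Risks: hydrogen-atom transfer to the crowded alkene may be slow. The C2 methylene may shift instead of C5. The cation may be captured by O (epoxide or bridged ether).
- Fallback, known chemistry, from 9 back to 11: a polar, electrophile-triggered halogenative semipinacol rearrangement. N-Iodosuccinimide in CH2Cl2 at −20 °C forms the iodonium ion on C6=C7, and C5 migrates anti to it. This gives (4S,6R,7S,9R,10R)-4,10-dibromo-9-hydroxy-7-iodo-5,5,9-trimethylspiro[5.5]undecan-1-one F1.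
- The iodine is then removed chemoselectively with Bu3SnH (1.0 equiv) and Et3B/air in toluene at −78 °C, because iodine abstraction is much faster than bromine abstraction. This delivers 11.

(b) Bromonium-triggered methyl shift 2 → 3 (step 2).
- Risks: closure to an epoxy bromide, or proton loss from the cation instead of methyl migration.
- Fallback, from 1 back to 3: the oxygen analogue followed by inversion. The enantiomeric ligand in the Me2Zn/Ti(OiPr)4 addition to 1 gives (S)-1,2-dimethylcyclopent-2-en-1-ol F2.
- Hydroxyl-directed epoxidation (VO(acac)2, t-BuOOH) then gives (1R,2S,5R)-1,2-dimethyl-6-oxabicyclo[3.1.0]hexan-2-ol F3.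
- BF3·OEt2 induces the epoxy-alcohol semipinacol methyl shift to (R)-3-hydroxy-2,2-dimethylcyclopentan-1-one F4.
- Appel bromination (CBr4, PPh3) on the cyclopentane with inversion gives 3.

(c) Cobalt-catalysed annulation 5 + 6 → 7 (step 4).
- Risks: the hindered propargylic alcohol may not engage, or low-valent cobalt may attack the C–Br bond.
- Fallback, from 6 and 3 back to 7 (it bypasses 4 and 5): ring B is made first on a simple alkyne and joined by carbonyl addition.
- Isoprene 6 and trimethylsilylacetylene under the same CoBr2(dppe)/Zn/ZnI2 catalysis give trimethyl(4-methylcyclohexa-1,4-dien-1-yl)silane F5.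
- Ipso-iododesilylation (NIS, MeCN) gives 1-iodo-4-methylcyclohexa-1,4-diene F6.
- t-BuLi (2 equiv, THF, −78 °C) gives (4-methylcyclohexa-1,4-dien-1-yl)lithium F7, which adds to ketone 3 at −78 °C to give 7 after aqueous quench.

**Further compounds**
F1 | step 7 | (4S,6R,7S,9R,10R)-4,10-dibromo-9-hydroxy-7-iodo-5,5,9-trimethylspiro[5.5]undecan-1-one | O=C1CC[C@H](Br)C(C)(C)[C@@]12[C@@H](I)C[C@@](C)(O)[C@H](Br)C2
F2 | step 2 | (S)-1,2-dimethylcyclopent-2-en-1-ol | O[C@@]1(C)CCC=C1C
F3 | step 2 | (1R,2S,5R)-1,2-dimethyl-6-oxabicyclo[3.1.0]hexan-2-ol | C[C@]1(O)CC[C@H]2O[C@@]12C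
F4 | step 2 | (R)-3-hydroxy-2,2-dimethylcyclopentan-1-one | O=C1CC[C@@H](O)C1(C)C
F5 | step 4 | trimethyl(4-methylcyclohexa-1,4-dien-1-yl)silane | CC1=CCC(=CC1)[Si](C)(C)C
F6 | step 4 | 1-iodo-4-methylcyclohexa-1,4-diene | CC1=CCC(I)=CC1
F7 | step 4 | (4-methylcyclohexa-1,4-dien-1-yl)lithium | [Li]C1=CCC(C)=CC1
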